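How strongly does the rate of making target in the flask, at 30 % conversion of the substrate, answer to the free catalyst charged?

common to all: substrate 0.50 M

|  | partner | free catalyst | remark |
|---|---|---|---|
| violet | 0.35 M | 1.7 mM | run made earlier |
| green | 0.35 M | 3.8 mM | run made earlier |
| amber | 0.52 M | 2.5 mM | run made earlier |
| flask | 0.350 M | 2.5 mM |  |

| run | time / min | target / % |
|---|---|---|
| violet | 0.200 | 4.9 |
| violet | 0.333 | 7.1 |
| violet | 0.500 | 10.9 |
| violet | 0.833 | 16.5 |
| violet | 1.33 | 25.1 |
| violet | 2.50 | 35.3 |
| green | 0.417 | 19.3 |
| green | 0.833 | 32.7 |
| green | 1.33 | 42.7 |
| green | 1.50 | 46.0 |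
| green | 2.00 | 48.7 |
| green | 2.50 | 48.5 |
| amber | 0.200 | 7.5 |
| amber | 0.333 | 11.0 |
| amber | 0.667 | 20.6 |
| amber | 1.33 | 35.7 |
| amber | 2.50 | 48.1 |

(readings scatter by 0.5 percentage points)

- apparent order in free catalyst when 30 % of the substrate are converted (percent change of the rate of making target for one percent more free catalyst charged)
- factor on the rate of making target when 30 % of the substrate are converted if free catalyst is charged twice over

- steps that have been proposed: substrate + free catalyst <-> catalyst intermediate A; catalyst intermediate A -> catalyst intermediate B; partner + catalyst intermediate B -> catalyst intermediate C; catalyst intermediate C -> by-product + catalyst intermediate D; catalyst intermediate D <-> free catalyst + target; 2 partner -> self-condensation product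

I followed one partner molecule, which at its fork either passes through the cycle into target or is lost to self-condensation product. Green's last reading made the partner lost per partner turned into target 0.443, and I carried this ratio as the loss odds. I assumed that these odds fall in inverse proportion to the free catalyst charged, which put the flask at 0.674. A partner molecule in the flask then had a chance of 59.7 % of reaching target. I also took the rate at fixed conversion to scale with free catalyst times that chance, which gave me an order of 1.40 and a factor of 2.50 on doubling. The forecast stood lower than my figures, at 1.3 and 2.4, holding that “Partner survival saturates as the catalyst rises”. The simulation gave 1.3 and 2.25, so my reckoning ran high on both.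

    substrate + free catalyst ⇌ catalyst intermediate A (K = 0.510 L mol⁻¹, k = 3.50 L mol⁻¹ s⁻¹)
    catalyst intermediate A → catalyst intermediate B (k = 990 s⁻¹)
    partner + catalyst intermediate B → catalyst intermediate C (k = 28.0 L mol⁻¹ s⁻¹)
    catalyst intermediate C → by-product + catalyst intermediate D (k = 100 s⁻¹)
    catalyst intermediate D ⇌ free catalyst + target (K = 0.540 M, k = 8.10 s⁻¹)
    2 partner → self-condensation product (k = 0.0260 L mol⁻¹ s⁻¹)

Without the self-condensation, the order in the flask falls from 1.3 to 1.0, so the excess over first order goes with that loss. By 4.00 min the flask held 0 % of its partner, the limiting reagent, and target stood at 43.4 % of the substrate, so its loss odds were 0.613 against my 0.674. Scaled to violet, the odds become 0.991 and put its end target at 35.2 % of the substrate. Violet's readings show no plateau to hold that figure against, for they were still climbing from 25.1 % at 1.33 min to 35.3 % at 2.50 min.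

The readings come from a simulation on assumed constants; scatter was added.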